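(The data come from a simulation for substances that don't exist; noise was put on by code.)

Minutes on the flask charged at 5.0 mM of starting material. Early times came first, and the first speaker noted that there are no readings of them: the earliest sample of the dusk run, at 0.417 min, lies far later than the 0.080 s asked about.

| flask | starting material | remark | time |
|---|---|---|---|
| dusk | 3.4 mM | run made earlier |  |
| spring | 7.5 mM | run made earlier |  |
| flask | 5.0 mM |  | 6.0 min |

| run | time / min | isomer of the product A / % | target / % | starting material / % |
|---|---|---|---|---|
| dusk | 0.417 | 63.9 | 2.3 | 0 |
| dusk | 1.00 | 63.8 | 2.1 | 0 |
| dusk | 2.00 | 63.1 | 1.7 | 0 |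
| dusk | 3.00 | 63.5 | 0.6 | 0.4 |
| dusk | 4.00 | 64.1 | 0.4 | 0.1 |
| dusk | 6.00 | 63.0 | 0 | 0.2 |
| dusk | 8.00 | 63.6 | 0.7 | 0.2 |
| spring | 1.00 | 63.2 | 2.2 | 0 |
| spring | 2.00 | 63.4 | 1.6 | 0 |
| spring | 3.00 | 63.1 | 1.2 | 0 |
| spring | 4.00 | 62.9 | 0.8 | 0.8 |
| spring | 5.00 | 62.9 | 0.4 | 0 |
| spring | 6.00 | 62.9 | 0.3 | 0 |
| spring | 8.00 | 63.4 | 0 | 0.2 |

(scatter of a reading: 0.3 percentage points)

1. share of isomer of the product A in isomer of the product A plus target at 0.080 s
2. share of isomer of the product A in isomer of the product A plus target at 6.0 min

- in percentages every species weighs as the starting material in it: one self-condensation product counts as two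
- the analysis behind the earlier runs scatters by 0.3 percentage points, standard deviation
- steps that have been proposed: starting material <-> other conformer; starting material -> target; other conformer -> isomer of the product A; other conformer <-> third conformer; third conformer -> third product; target <-> isomer of the product B; target -> over-reaction product; 2 other conformer -> self-condensation product

She pointed out that on the proposed steps target forms straight from starting material, whereas isomer of the product A forms from other conformer, and none of that is charged. At time zero, she argued, isomer of the product A has a lag (an induction period) and target has none, so the comparison of rates opens for target and drifts towards isomer of the product A. She expected a low early share but gave no figure.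

The second speaker took the late end from the spring run. There c(isomer of the product A) stays flat within the scatter, while c(target) fades from 2.2% to 0.4%, which he read as a first-order fade of 0.426 min⁻¹, a reading with large scatter. Carried on to 6.0 min, that reckons 0.261% of target in the spring run. He called c(target) over c(isomer of the product A) at that time the tail ratio, here 0.415%, and the late share he gave for the flask is 99.6%.

The forecast stood at 95% for the early time and 99.5% for the late one, with the remark “The runs cannot test this.”

The flask gives 9.74% and 99.5%.

    starting material ⇌ other conformer (K = 2.30, k = 1.55 s⁻¹)
    starting material → target (k = 0.398 s⁻¹)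
    other conformer → isomer of the product A (k = 0.695 s⁻¹)
    other conformer ⇌ third conformer (K = 0.985, k = 0.0512 s⁻¹)
    third conformer → third product (k = 0.0933 s⁻¹)
    target ⇌ isomer of the product B (K = 6.40, k = 0.170 s⁻¹)
    target → over-reaction product (k = 0.0549 s⁻¹)
    2 other conformer → self-condensation product (k = 3.42 M⁻¹ s⁻¹)

In this flask, c(isomer of the product A) and c(target) stand level at 15.8% only after 0.0135 min, later than the early time asked. At 6.0 min the tail ratio of this flask is 0.533%, where the second speaker had reckoned 0.415% from the spring readings. The neighbouring flask, charged at 8.5 mM, holds 0.336% of target and 62.9% of isomer of the product A at that time, a tail ratio of 0.534%, and its share is 99.5%.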